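## Plan

- Numbering follows 1H-isochromene (C1, O2, C3, C4, C4a, C5–C8, C8a). Retrosynthetic cuts, in order: O2–C3 of the pyran (oxa-conjugate addition of the C1 hydroxyl to a C4a-alkynyl enone); then C4a–C5 and C6–C7 of the carbocycle together ([4+2] cycloaddition); then C4–C4a (Sonogashira) and the furan ring.
- Enabling feature: the carbocycle is a 6-hydroxycyclohex-2-enone. The tertiary carbinol C7 and the enone β-carbon C4a stand 1,4 across the ring with C8=O and C8a between them, so the C7 oxygen can be tied back to C4a as the ring oxygen of a 3-silyloxyfuran (C7=C8(OSi)–C8a=C4a). C5–C6 is then the dienophile, an (E)-enol ester that already carries the orsellinate.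
- Forward order: furan (helper ring) → 7-oxanorbornene (carbocycle closed, oxygen bridge as temporary ring) → bridge opened to the C7-hydroxy enone → C5 carboxyl helper removed → pyran closed last.
- Helpers: the oxygen bridge, the N-acyl oxazolidinone on C5 (activates the dienophile and binds the catalyst), and three silyl groups; all leave in steps 15–17.
- Stereochemistry: C6 and C7 are both created in the cycloaddition. The absolute sense comes from the (S,S)-bis(oxazoline) copper catalyst, the cis C6–O/C7–O relation from the endo-imide/exo-aroyloxy geometry of the (E)-enol ester. Neither centre is touched again.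

Key step: step 14

Remark: ethyl lactate is used as the racemate because its stereocentre is erased in step 2; the target is (6S,7S), with the C6 ester and C7 hydroxyl cis.

## Route

Step 1
Reactants: 1 ethyl lactate (racemic); 2 ethyl acrylate
Product: 3 ethyl 5-methyl-4-oxotetrahydrofuran-3-carboxylate
Conditions: NaH, THF, 0 °C to rt; aq. HCl
Reagents that add atoms: none
Why: Tandem oxa-Michael addition of the lactate alkoxide to the acrylate and Dieckmann condensation of the resulting ester enolate onto the lactate ester should give the cyclic β-keto ester, whose acidity drives the equilibrium.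

Step 2
Reactants: 3 ethyl 5-methyl-4-oxotetrahydrofuran-3-carboxylate
Product: 6 ethyl 4-hydroxy-5-methylfuran-3-carboxylate, via 3-phenylselanyl keto ester 4 (not isolated), via selenoxide 5 (not isolated)
Conditions: PhSeCl, pyridine, CH2Cl2, 0 °C; then 30% H2O2, 0 °C to rt
Reagents that add atoms: none
Why: α-Selenenylation of the β-keto ester and selenoxide syn-elimination toward the only β-hydrogens (the ring CH2–O) should give the 4-oxo-4,5-dihydrofuran, which tautomerises to the hydrogen-bonded aromatic 3-hydroxyfuran.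

Step 3
Reactants: 6 ethyl 4-hydroxy-5-methylfuran-3-carboxylate
Product: 7 ethyl 5-methyl-4-(triisopropylsilyloxy)furan-3-carboxylate
Conditions: i-Pr3SiOTf, 2,6-lutidine, CH2Cl2, 0 °C
Reagents that add atoms: triisopropylsilyl trifluoromethanesulfonate, CC(C)[Si](OS(=O)(=O)C(F)(F)F)(C(C)C)C(C)C
Why: O-Silylation of the enolic hydroxyl; the bulky silyl group is chosen to resist migration and to survive lithiation, hydride reduction and hydroperoxide.

Step 4
Reactants: 7 ethyl 5-methyl-4-(triisopropylsilyloxy)furan-3-carboxylate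
Product: 9 ethyl 2-iodo-5-methyl-4-(triisopropylsilyloxy)furan-3-carboxylate, via 2-lithiofuran 8 (not isolated)
Conditions: LiN(i-Pr)2, THF, −78 °C; then I2
Reagents that add atoms: iodine, II
Why: Directed ortho-lithiation at the only free ring position (α to the ring oxygen and ortho to the ester) followed by iodine quench.

Step 5
Reactants: 10 (E)-but-2-enal
Product: 11 (E)-pent-3-en-1-yne
Conditions: Me3SiCHN2, LiN(i-Pr)2, THF, −78 °C to rt
Reagents that add atoms: trimethylsilyldiazomethane, C[Si](C)(C)C=[N+]=[N-]
Why: Colvin rearrangement (1,2-addition, Peterson elimination, loss of N2 and 1,2-hydrogen shift of the alkylidene carbene) homologates the enal to the enyne without conjugate addition and without touching the (E)-alkene; the volatile product is used as a solution.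

Step 6
Reactants: 9 ethyl 2-iodo-5-methyl-4-(triisopropylsilyloxy)furan-3-carboxylate; 11 (E)-pent-3-en-1-yne
Product: 12 ethyl 5-methyl-2-[(E)-pent-3-en-1-yn-1-yl]-4-(triisopropylsilyloxy)furan-3-carboxylate
Conditions: Pd(PPh3)2Cl2, CuI, Et3N, THF, rt
Reagents that add atoms: none
Why: Sonogashira coupling of an electron-poor 2-iodofuran with a terminal alkyne under mild amine conditions that leave the silyl enol ether and the alkene geometry intact.

Step 7
Reactants: 12 ethyl 5-methyl-2-[(E)-pent-3-en-1-yn-1-yl]-4-(triisopropylsilyloxy)furan-3-carboxylate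
Product: 13 {5-methyl-2-[(E)-pent-3-en-1-yn-1-yl]-4-(triisopropylsilyloxy)furan-3-yl}methanol
Conditions: i-Bu2AlH, CH2Cl2, −78 °C; aq. work-up
Reagents that add atoms: none
Why: Hydride reduction of the furoate ester to the primary alcohol (the future C1) at low temperature, where enyne and silyl enol ether are inert.

Step 8
Reactants: 13 {5-methyl-2-[(E)-pent-3-en-1-yn-1-yl]-4-(triisopropylsilyloxy)furan-3-yl}methanol
Product: 14 tert-butyl({5-methyl-2-[(E)-pent-3-en-1-yn-1-yl]-4-(triisopropylsilyloxy)furan-3-yl}methoxy)diphenylsilane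
Conditions: t-BuPh2SiCl, imidazole, DMF, 0 °C
Reagents that add atoms: tert-butylchlorodiphenylsilane, CC(C)(C)[Si](Cl)(c1ccccc1)c1ccccc1
Why: Silylation of the primary alcohol keeps the hydroxymethyl group away from the Lewis acid and the alkyne until the last step; the acid-stable silyl group is chosen to survive step 15.

Step 9
Reactants: 15 2,4-dihydroxy-6-methylbenzaldehyde
Product: 16 2-hydroxy-6-methyl-4-(triisopropylsilyloxy)benzaldehyde
Conditions: i-Pr3SiCl, imidazole, CH2Cl2, 0 °C
Reagents that add atoms: chlorotriisopropylsilane, CC(C)[Si](Cl)(C(C)C)C(C)C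
Why: The 4-hydroxyl is more acidic and unhindered, whereas the 2-hydroxyl is hydrogen-bonded to the aldehyde, so monosilylation should occur at O4.

Step 10
Reactants: 16 2-hydroxy-6-methyl-4-(triisopropylsilyloxy)benzaldehyde
Product: 17 2-methoxy-6-methyl-4-(triisopropylsilyloxy)benzaldehyde
Conditions: MeI, Ag2O, MeCN, rt
Reagents that add atoms: iodomethane, CI
Why: Silver-oxide-mediated O-methylation of the chelated phenol under non-basic conditions that spare the aryl silyl ether.

Step 11
Reactants: 17 2-methoxy-6-methyl-4-(triisopropylsilyloxy)benzaldehyde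
Product: 18 2-methoxy-6-methyl-4-(triisopropylsilyloxy)benzoic acid
Conditions: NaClO2, NaH2PO4, 2-methyl-2-butene, t-BuOH/H2O, rt
Reagents that add atoms: sodium chlorite, [Na+].[O-]Cl=O
Why: Pinnick oxidation converts the hindered aldehyde to the acid at buffered pH, the alkene scavenger protecting the electron-rich ring from hypochlorite.

Step 12
Reactants: 19 propiolic acid; 20 oxazolidin-2-one
Product: 22 3-propioloyloxazolidin-2-one, via mixed anhydride 21 (not isolated)
Conditions: t-BuCOCl, Et3N, THF, −20 °C; then 20, LiCl, rt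
Reagents that add atoms: none
Why: N-Acylation of the oxazolidinone through the pivalic mixed anhydride, the lithium-complexed carbamate attacking the less hindered propioloyl carbonyl.

Step 13
Reactants: 18 2-methoxy-6-methyl-4-(triisopropylsilyloxy)benzoic acid; 22 3-propioloyloxazolidin-2-one
Product: 23 (E)-3-oxo-3-(2-oxooxazolidin-3-yl)prop-1-en-1-yl 2-methoxy-6-methyl-4-(triisopropylsilyloxy)benzoate
Conditions: N-methylmorpholine (20 mol %), CH2Cl2, rt
Reagents that add atoms: none
Why: Amine-catalysed conjugate addition of the carboxylate to the ynimide gives the (E)-enol ester; the hindered 2,6-disubstituted aryl ester is thus made through its carboxylate oxygen and not by acylation of a hindered alcohol.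

Step 14
Reactants: 14 tert-butyl({5-methyl-2-[(E)-pent-3-en-1-yn-1-yl]-4-(triisopropylsilyloxy)furan-3-yl}methoxy)diphenylsilane; 23 (E)-3-oxo-3-(2-oxooxazolidin-3-yl)prop-1-en-1-yl 2-methoxy-6-methyl-4-(triisopropylsilyloxy)benzoate
Product: 24 (1S,4S,5S,6S)-7-oxabicyclo[2.2.1]hept-2-ene cycloadduct (5-endo imide; 6-exo aroyloxy)
Conditions: Cu(SbF6)2·(S,S)-tBu-box (10 mol %; box = 2,2'-(propane-2,2-diyl)bis[(4S)-4-tert-butyl-4,5-dihydrooxazole]), 4 Å MS, CH2Cl2, −78 to −40 °C
Reagents that add atoms: none
Why: The 3-silyloxy group makes the methyl-bearing furan carbon (C7) the nucleophilic diene terminus and the chelated imide makes the aroyloxy-bearing β-carbon (C6) of 23 the electrophilic one, so a concerted but asynchronous [4+2] cycloaddition should join C7 to C6 and C4a to C5 and not the reverse (a stepwise Mukaiyama–Michael addition with ring closure of the zwitterion would end at the same adduct). The closest known reaction type is the copper bis(oxazoline)-catalysed Diels–Alder reaction of furan with N-acryloyl oxazolidinones, together with the Diels–Alder reactions of 3-alkoxy- and 3-silyloxyfurans. The carbocycle C4a–C5–C6–C7–C8–C8a closes as a suprafacial [4π+2π] cycloaddition onto the furan, whose oxygen stays as a temporary C7–O–C4a bridge. C5 and C6 are set by the catalyst: in the square-planar divalent copper chelate of the s-cis imide a tert-butyl group of the (S,S)-ligand shields one face, so the diene adds to the Cα-re/Cβ-re face (5S,6S). C7 and C4a follow from the endo orientation of the chelated imide, which with the (E)-enol ester places the aroyloxy group exo, that is cis to the bridging oxygen (7S, the later cis C6–O/C7–O pair). The step needs regio-, endo- and facial selectivity, secured respectively by the matched polarisation of both partners, by kinetic control at low temperature and by the C2-symmetric ligand.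

Step 15
Reactants: 24 cycloadduct
Product: 26 (1R,5S,6S)-5-hydroxy-5-methyl-4-oxo-2-[(E)-pent-3-en-1-yn-1-yl]-3-(silyloxymethyl)-6-(aroyloxy)cyclohex-2-ene-1-carboxylic acid, via bridged acid 25 (not isolated)
Conditions: LiOH, H2O2, THF/H2O, 0 °C; Na2SO3; then CF3CO2H, CH2Cl2, 0 °C
Reagents that add atoms: lithium hydroperoxide formed from LiOH and H2O2, [Li+].[O-]O
Why: Hydroperoxide should attack the exocyclic imide carbonyl (the 2,6-disubstituted aryl ester and the silyl enol ether are far less electrophilic) to give acid 25, and acid then ionises the C4a–O bond of the vinylogous silyl acetal with silyloxy assistance (the acid unmasking known for β-alkoxy silyl enol ethers), which after loss of the silyl group leaves the C8 enone and the free C7 hydroxyl without touching C5–C7.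

Step 16
Reactants: 26 enone acid
Product: 28 (1S,2S)-2-hydroxy-2-methyl-3-oxo-5-[(E)-pent-3-en-1-yn-1-yl]-4-(silyloxymethyl)cyclohex-4-en-1-yl 2-methoxy-6-methyl-4-(triisopropylsilyloxy)benzoate, via N-acyloxyphthalimide 27 (not isolated)
Conditions: N-hydroxyphthalimide, i-PrN=C=N-i-Pr, CH2Cl2, 0 °C; then diethyl 2,6-dimethyl-1,4-dihydropyridine-3,5-dicarboxylate, Ru(bpy)3(PF6)2 (1 mol %), blue LED, rt
Reagents that add atoms: none
Why: Reductive decarboxylation of a redox-active ester: single-electron reduction expels phthalimide and CO2, and the C5 radical, allylic to the enone, takes a hydrogen atom from the dihydropyridine at the less hindered C5, with no carbanion at C5 (so the β-aroyloxy group should not be expelled) and no thiyl radical (so the (E)-propenyl group should not isomerise).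

Step 17
Reactants: 28 silylated alkynyl enone
Product: 30 comazaphilone G, via desilylated ynenone 29 (not isolated)
Conditions: Bu4NF, AcOH, THF, 0 °C to rt; then DABCO (20 mol %)
Reagents that add atoms: none
Why: Buffered fluoride should remove both silyl ethers, and amine-catalysed oxa-conjugate (1,6) addition of the C1 hydroxyl to the δ-carbon C3 of the ynenone closes the pyran in the 6-endo-dig mode (attack at C4 would give an unstabilised vinyl anion), protonation at C4 then giving the 2H-pyran dienone with C6 and C7 untouched.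

## Compound list

1 | ethyl lactate (racemic) | CCOC(=O)C(C)O | starting material
2 | ethyl acrylate | C=CC(=O)OCC | starting material
3 | ethyl 5-methyl-4-oxotetrahydrofuran-3-carboxylate (stereoisomer and enol mixture) | CCOC(=O)C1COC(C)C1=O | intermediate
4 | ethyl 5-methyl-4-oxo-3-(phenylselanyl)tetrahydrofuran-3-carboxylate | CCOC(=O)C1([Se]c2ccccc2)COC(C)C1=O | intermediate (not isolated)
5 | selenoxide of 4 | CCOC(=O)C1([Se](=O)c2ccccc2)COC(C)C1=O | intermediate (not isolated)
6 | ethyl 4-hydroxy-5-methylfuran-3-carboxylate | CCOC(=O)c1coc(C)c1O | intermediate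
7 | ethyl 5-methyl-4-(triisopropylsilyloxy)furan-3-carboxylate | CCOC(=O)c1coc(C)c1O[Si](C(C)C)(C(C)C)C(C)C | intermediate
8 | ethyl 2-lithio-5-methyl-4-(triisopropylsilyloxy)furan-3-carboxylate | CCOC(=O)c1c([Li])oc(C)c1O[Si](C(C)C)(C(C)C)C(C)C | intermediate (not isolated)
9 | ethyl 2-iodo-5-methyl-4-(triisopropylsilyloxy)furan-3-carboxylate | CCOC(=O)c1c(I)oc(C)c1O[Si](C(C)C)(C(C)C)C(C)C | intermediate
10 | (E)-but-2-enal | C/C=C/C=O | starting material
11 | (E)-pent-3-en-1-yne | C/C=C/C#C | intermediate
12 | ethyl 5-methyl-2-[(E)-pent-3-en-1-yn-1-yl]-4-(triisopropylsilyloxy)furan-3-carboxylate | CCOC(=O)c1c(C#C/C=C/C)oc(C)c1O[Si](C(C)C)(C(C)C)C(C)C | intermediate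
13 | {5-methyl-2-[(E)-pent-3-en-1-yn-1-yl]-4-(triisopropylsilyloxy)furan-3-yl}methanol | OCc1c(C#C/C=C/C)oc(C)c1O[Si](C(C)C)(C(C)C)C(C)C | intermediate
14 | tert-butyl({5-methyl-2-[(E)-pent-3-en-1-yn-1-yl]-4-(triisopropylsilyloxy)furan-3-yl}methoxy)diphenylsilane (diene) | Cc1oc(C#C/C=C/C)c(CO[Si](c2ccccc2)(c2ccccc2)C(C)(C)C)c1O[Si](C(C)C)(C(C)C)C(C)C | intermediate
15 | 2,4-dihydroxy-6-methylbenzaldehyde | Cc1cc(O)cc(O)c1C=O | starting material
16 | 2-hydroxy-6-methyl-4-(triisopropylsilyloxy)benzaldehyde | Cc1cc(O[Si](C(C)C)(C(C)C)C(C)C)cc(O)c1C=O | intermediate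
17 | 2-methoxy-6-methyl-4-(triisopropylsilyloxy)benzaldehyde | COc1cc(O[Si](C(C)C)(C(C)C)C(C)C)cc(C)c1C=O | intermediate
18 | 2-methoxy-6-methyl-4-(triisopropylsilyloxy)benzoic acid | COc1cc(O[Si](C(C)C)(C(C)C)C(C)C)cc(C)c1C(=O)O | intermediate
19 | propiolic acid | C#CC(=O)O | starting material
20 | oxazolidin-2-one | O=C1NCCO1 | starting material
21 | pivalic propiolic anhydride | C#CC(=O)OC(=O)C(C)(C)C | intermediate (not isolated)
22 | 3-propioloyloxazolidin-2-one | C#CC(=O)N1CCOC1=O | intermediate
23 | (E)-3-oxo-3-(2-oxooxazolidin-3-yl)prop-1-en-1-yl 2-methoxy-6-methyl-4-(triisopropylsilyloxy)benzoate (dienophile) | O=C(/C=C/OC(=O)c1c(C)cc(O[Si](C(C)C)(C(C)C)C(C)C)cc1OC)N1CCOC1=O | intermediate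
24 | (1S,4S,5S,6S)-1-methyl-5-[(2-oxooxazolidin-3-yl)carbonyl]-4-[(E)-pent-3-en-1-yn-1-yl]-3-[(tert-butyldiphenylsilyloxy)methyl]-2-(triisopropylsilyloxy)-7-oxabicyclo[2.2.1]hept-2-en-6-yl 2-methoxy-6-methyl-4-(triisopropylsilyloxy)benzoate | C[C@@]12O[C@@](C#C/C=C/C)(C(CO[Si](c3ccccc3)(c3ccccc3)C(C)(C)C)=C1O[Si](C(C)C)(C(C)C)C(C)C)[C@@H](C(=O)N3CCOC3=O)[C@@H]2OC(=O)c2c(C)cc(O[Si](C(C)C)(C(C)C)C(C)C)cc2OC | intermediate
25 | (1S,4S,5S,6S)-bridged carboxylic acid corresponding to 24 | C[C@@]12O[C@@](C#C/C=C/C)(C(CO[Si](c3ccccc3)(c3ccccc3)C(C)(C)C)=C1O[Si](C(C)C)(C(C)C)C(C)C)[C@@H](C(=O)O)[C@@H]2OC(=O)c2c(C)cc(O[Si](C(C)C)(C(C)C)C(C)C)cc2OC | intermediate (not isolated)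
26 | (1R,5S,6S)-5-hydroxy-6-{[2-methoxy-6-methyl-4-(triisopropylsilyloxy)benzoyl]oxy}-5-methyl-4-oxo-2-[(E)-pent-3-en-1-yn-1-yl]-3-[(tert-butyldiphenylsilyloxy)methyl]cyclohex-2-ene-1-carboxylic acid | C/C=C/C#CC1=C(CO[Si](c2ccccc2)(c2ccccc2)C(C)(C)C)C(=O)[C@@](C)(O)[C@@H](OC(=O)c2c(C)cc(O[Si](C(C)C)(C(C)C)C(C)C)cc2OC)[C@@H]1C(=O)O | intermediate
27 | N-acyloxyphthalimide ester of 26 | C/C=C/C#CC1=C(CO[Si](c2ccccc2)(c2ccccc2)C(C)(C)C)C(=O)[C@@](C)(O)[C@@H](OC(=O)c2c(C)cc(O[Si](C(C)C)(C(C)C)C(C)C)cc2OC)[C@@H]1C(=O)ON1C(=O)c2ccccc2C1=O | intermediate (not isolated)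
28 | (1S,2S)-2-hydroxy-2-methyl-3-oxo-5-[(E)-pent-3-en-1-yn-1-yl]-4-[(tert-butyldiphenylsilyloxy)methyl]cyclohex-4-en-1-yl 2-methoxy-6-methyl-4-(triisopropylsilyloxy)benzoate | C/C=C/C#CC1=C(CO[Si](c2ccccc2)(c2ccccc2)C(C)(C)C)C(=O)[C@@](C)(O)[C@@H](OC(=O)c2c(C)cc(O[Si](C(C)C)(C(C)C)C(C)C)cc2OC)C1 | intermediate
29 | (1S,2S)-2-hydroxy-4-(hydroxymethyl)-2-methyl-3-oxo-5-[(E)-pent-3-en-1-yn-1-yl]cyclohex-4-en-1-yl 4-hydroxy-2-methoxy-6-methylbenzoate | C/C=C/C#CC1=C(CO)C(=O)[C@@](C)(O)[C@@H](OC(=O)c2c(C)cc(O)cc2OC)C1 | intermediate (not isolated)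
30 | comazaphilone G, (6S,7S)-7-hydroxy-7-methyl-8-oxo-3-[(E)-prop-1-en-1-yl]-5,6,7,8-tetrahydro-1H-isochromen-6-yl 4-hydroxy-2-methoxy-6-methylbenzoate | C/C=C/C1=CC2=C(CO1)C(=O)[C@@](C)(O)[C@@H](OC(=O)c1c(C)cc(O)cc1OC)C2 | target

## Step count and risks

Total steps: 17. Longest linear sequence: 11 steps (steps 1–4, 6–8 and 14–17).

Steps most likely to fail:

**Step 14.** Possible failures are conjugate addition with silyl transfer and no ring closure, β-elimination of the aroyloxy group from the copper-bound enolate, cycloreversion, or insufficient endo or facial selectivity at two fully substituted bridgeheads.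
Fallback: stereocontrol is moved from the catalyst to a covalently bound auxiliary, whose diastereomeric adducts can be separated. The fallback sets out from diene 14, acid 18 and mixed anhydride 21. Anhydride 21 is treated with (R)-4-benzyloxazolidin-2-one and LiCl to give (R)-4-benzyl-3-propioloyloxazolidin-2-one F1. Acid 18 is added under N-methylmorpholine catalysis to give the (E)-enol ester (E)-3-[(R)-4-benzyl-2-oxooxazolidin-3-yl]-3-oxoprop-1-en-1-yl 2-methoxy-6-methyl-4-(triisopropylsilyloxy)benzoate F2. F2 and 14 are combined under Me2AlCl in CH2Cl2 at −78 °C; in the aluminium chelate the benzyl group shields the face opposite to the one required, giving the auxiliary-bearing oxanorbornene F3 with the ring configuration of 24. LiOH/H2O2 and then CF3CO2H, as in step 15, release the auxiliary, and the route is rejoined at 26.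

**Step 16.** Possible failures are β-elimination of the aroyloxy group once the acid is activated, hydrogen delivery at C8a instead of C5, or isomerisation of the (E)-propenyl group by energy transfer from the photocatalyst.
Fallback: radical generation is changed from photoredox single-electron reduction to a thermal or visible-light radical chain. The fallback sets out from 26, which is converted with 2-mercaptopyridine N-oxide and dicyclohexylcarbodiimide (dark, 0 °C, no amine base) into the O-acyl thiohydroxamate of 26 F4. Brief irradiation with a tungsten lamp at 0 °C in the presence of t-BuSH should give 28, where the route is rejoined.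

**Step 17.** Possible failures are base-induced loss of the aroyloxy group through the C5 dienolate, competing 5-exo closure, or intermolecular addition of the phenol to the ynenone.
Fallback: desilylation and ring closure are separated and the closure is switched from base to π-acid activation. The fallback sets out from 28, which is desilylated with HF·pyridine in THF/pyridine, and 29 is isolated. Neutral 6-endo-dig cycloisomerisation with AuCl(PPh3)/AgOTf (2 mol %) in CH2Cl2 should then give 30. No further compound is made (F0).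

## Further compounds

F1 | step 14 | (R)-4-benzyl-3-propioloyloxazolidin-2-one | C#CC(=O)N1[C@H](Cc2ccccc2)COC1=O
F2 | step 14 | (E)-3-[(R)-4-benzyl-2-oxooxazolidin-3-yl]-3-oxoprop-1-en-1-yl 2-methoxy-6-methyl-4-(triisopropylsilyloxy)benzoate | O=C(/C=C/OC(=O)c1c(C)cc(O[Si](C(C)C)(C(C)C)C(C)C)cc1OC)N1[C@H](Cc2ccccc2)COC1=O
F3 | step 14 | (1S,4S,5S,6S)-cycloadduct bearing the (R)-4-benzyloxazolidinone | C[C@@]12O[C@@](C#C/C=C/C)(C(CO[Si](c3ccccc3)(c3ccccc3)C(C)(C)C)=C1O[Si](C(C)C)(C(C)C)C(C)C)[C@@H](C(=O)N3[C@H](Cc4ccccc4)COC3=O)[C@@H]2OC(=O)c2c(C)cc(O[Si](C(C)C)(C(C)C)C(C)C)cc2OC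
F4 | step 16 | O-acyl thiohydroxamate of 26 | C/C=C/C#CC1=C(CO[Si](c2ccccc2)(c2ccccc2)C(C)(C)C)C(=O)[C@@](C)(O)[C@@H](OC(=O)c2c(C)cc(O[Si](C(C)C)(C(C)C)C(C)C)cc2OC)[C@@H]1C(=O)ON1C=CC=CC1=S
F0 | step 17 | none | none
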